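At early times a chain of additions shows its order plainly: bis adduct, taken here as two reagent steps, grows with the square of the substrate's exposure to reagent, and triple product, taken as 3 steps, grows with its cube.

in all of them: substrate 0.050 M

| charge | reagent | scavenger | remark | time |
|---|---|---|---|---|
| Monday's | 0.035 M | 0.060 M | run made earlier |  |
| Saturday's | 0.30 M | 0.060 M | run made earlier |  |
| epsilon | 0.0250 M | 0.0600 M |  | 25 min |
| zeta | 0.150 M | 0.0600 M |  | 25 min |
| theta | 0.200 M | 0.0600 M |  | 25 min |

| run | time / min | triple product / % | bis adduct / % |
|---|---|---|---|
| Monday's | 4.00 | 0 | 0 |
| Monday's | 8.00 | 0 | 0.6 |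
| Monday's | 10.0 | 0.4 | 0.9 |
| Monday's | 15.0 | 0 | 1.0 |
| Monday's | 20.0 | 0.1 | 1.6 |
| Monday's | 25.0 | 0.1 | 1.9 |
| Saturday's | 4.00 | 2.3 | 9.2 |
| Saturday's | 8.00 | 8.5 | 16.6 |
| Saturday's | 10.0 | 11.3 | 17.7 |
| Saturday's | 15.0 | 18.7 | 20.3 |
| Saturday's | 20.0 | 23.7 | 21.7 |
| Saturday's | 25.0 | 29.0 | 22.1 |

(each reading ± 0.3 percentage points)



- final triple product, as a percentage of the substrate charged, for each flask in turn (epsilon, zeta, theta)

Exposure here means the reagent concentration summed over time. If each step is pseudo-first-order in its chain species, flasks at equal exposure hold the same bis adduct and triple product, whatever their charges and times.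

Monday's table shows how exposure grows. Bis adduct rises from 0.6% at 8.00 min to 1.9% at 25.0 min, a factor of 3.17, where steady exposure would give 9.77. So Monday's reagent appears to fade, and these readings put the growth of its exposure at the square root of that measured factor, 1.78. With a scatter of 0.3 percentage points on the first reading, this factor is rough.

Now take the fading as equal at every charge, and Saturday's early exposure as steady, which is a simplification. The equivalent Saturday time is then the minute at which Saturday had reached the exposure a new flask reaches at 25 min: 8.00 min times the ratio of the charge to Saturday's, times that factor. For zeta it is 7.12 min, for theta 9.49 min and for epsilon 1.19 min.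

Saturday's triple-product column then answers directly. Zeta falls between the rows at 4.00 min and 8.00 min, which gives 7.13%. Theta falls between the rows at 8.00 min and 10.0 min, which gives 10.6%. Epsilon falls before the first row, so the cube from 2.3% gives 0.0600%.

The forecast, shading its last two values down because “the second step seems steeper than first order in reagent”, reads 0.05%, 6% and 12.5%, so it stands above this reckoning for theta and below it for zeta.

The flasks give 0.0493%, 6.85% and 13.2%, so theta stands above its reckoned value.

    substrate + reagent → first product + released group (k = 0.950 /M/min)
    reagent + first product → bis adduct + released group (k = 0.400 /M/min)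
    reagent + bis adduct → triple product + released group (k = 0.740 /M/min)
    reagent + triple product → tetra adduct + released group (k = 0.0160 /M/min)
    reagent + released group ⇌ idle adduct, settled at all times (K = 5.60 /M)
    scavenger + released group → scavenged by-product (k = 120 /M/min)
    reagent ⇌ dormant form (K = 2.40, k = 0.0820 /min)
    released group → by-product carried off (k = 0.00490 /min)

In epsilon, reagent at the start turns into dormant form 1.7 times as fast (forward step alone) as it is used on substrate, and that step has 96% of its turnover up to 25 min behind it by 12.5 min. Zeta's final bis adduct of 14.8% lies between Saturday's 9.2% and 16.6%, the rows around its equivalent time of 7.12 min, while theta, reckoned at 9.49 min, ends with more bis adduct than Saturday's 10.0 min row, 19.1% against 17.7%.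

All runs were generated by integration from invented constants; scatter was added.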